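The ten-membered carbocycle is disconnected at C1–C10. The vicinal pair C1 (allylic carbinol next to C2=C3) and C10 (isopropyl, read as isopropenyl) is the homoallylic alcohol that a [2,3]-Wittig shift leaves behind. In one operation the shift forms C1–C10, contracts a 13-membered bis-allylic ether (C1–O–C12H2–C11(Me)=C10, all three ring olefins ring-cis) to the cyclodecadiene, and sets C1 and C10 from the C9 stereocentre. The ether carries unlike silyl ethers at O9 (TBS) and O14 (TBDPS), because O9 must be acetylated before C14 is oxidised; a free C9 hydroxyl would trap the C14 aldehyde as a lactol. The ether is assembled from nerol, (S)-glycidol and two phosphonates.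

Key step: step 17

Remark: the ring numbering of the target is kept for all intermediates (C11 = isopropyl methine, C12 = the carbon that is O-bound in the macrocyclic ether, C13 = the other isopropyl methyl, C14 = carboxyl carbon on C7, C15 = methyl on C3); TBS = tert-butyldimethylsilyl, TBDPS = tert-butyldiphenylsilyl, PMB = 4-methoxybenzyl.

Step 1
Reactants: 1 nerol
Product: 2 nerol TBS ether, (Z)-tert-butyl[(3,7-dimethylocta-2,6-dien-1-yl)oxy]dimethylsilane
Conditions: TBSCl, imidazole, CH2Cl2, 0 °C to rt
Reagents that add atoms: tert-butyldimethylsilyl chloride, CC(C)(C)[Si](C)(C)Cl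
Why: Standard silylation of a primary allylic alcohol; a primary TBS ether is chosen for O1 because it can later be cleaved beside a secondary TBS and a TBDPS ether.

Step 2
Reactants: 2 nerol TBS ether
Product: 3 6,7-epoxide of 2 (racemic at the oxirane CH)
Conditions: mCPBA (1.0 equiv), CH2Cl2, −20 to 0 °C
Reagents that add atoms: meta-chloroperoxybenzoic acid, OOC(=O)c1cccc(Cl)c1
Why: Prilezhaev epoxidation should select the remote isopropylidene olefin, which is more electron-rich and less hindered than C2=C3 (deactivated by the allylic C–O bond); the new stereocentre is lost in step 3.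

Step 3
Reactants: 3 6,7-epoxide
Product: 5 (Z)-6-[(tert-butyldimethylsilyl)oxy]-4-methylhex-4-enal, via vicinal diol 4 (not isolated)
Conditions: H5IO6, THF/Et2O, 0 °C
Reagents that add atoms: none
Why: Periodic acid hydrolyses the trisubstituted epoxide (water enters at the tertiary carbon) and cleaves the glycol (Malaprade cleavage) to acetone and the C1–C6 aldehyde, whose carbonyl oxygen is the former epoxide oxygen; the short, cold exposure should spare the TBS ether and the Z olefin.

Step 4
Reactants: 6 (S)-glycidol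
Product: 7 (R)-2-{[(4-methoxybenzyl)oxy]methyl}oxirane
Conditions: NaH, PMBCl, n-Bu4NI (cat.), THF, 0 °C to rt
Reagents that add atoms: 4-methoxybenzyl chloride, COc1ccc(CCl)cc1
Why: Williamson etherification of the primary alkoxide leaves the oxirane stereocentre untouched (the descriptor changes from S to R only through the priority change), and a benzyl-type ether cannot migrate to the neighbouring alkoxide formed in step 5.

Step 5
Reactants: 7 (R)-PMB glycidyl ether; 8 triethyl phosphonoacetate
Product: 10 diethyl [(5R)-5-{[(4-methoxybenzyl)oxy]methyl}-2-oxooxolan-3-yl]phosphonate, via hydroxy phosphonoester 9 (not isolated)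
Conditions: NaH, toluene, 90 °C; aq. NH4Cl
Reagents that add atoms: none
Why: The sodium phosphonoacetate carbanion opens the oxirane at its unsubstituted carbon (SN2, stereocentre untouched) and the C9 alkoxide lactonises onto the ethyl ester (5-exo-trig acyl substitution), giving the α-phosphono-γ-butyrolactone as a mixture at C7, which becomes sp2 in step 6.

Step 6
Reactants: 10 phosphonolactone; 5 C1–C6 aldehyde
Product: 11 (3E,5R)-3-{(4Z)-6-[(tert-butyldimethylsilyl)oxy]-4-methylhex-4-en-1-ylidene}-5-{[(4-methoxybenzyl)oxy]methyl}oxolan-2-one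
Conditions: NaH, THF, 0 °C; then 5, 0 °C to rt
Reagents that add atoms: none
Why: Horner–Wadsworth–Emmons olefination of the stabilised lactone phosphonate should give the thermodynamically preferred E-alkylidene lactone (C5 anti to the carbonyl C14 and therefore cis to C8, as the ring needs); a minor Z isomer would be removed by chromatography.

Step 7
Reactants: 11 alkylidene lactone
Product: 12 seco diol (C14-OH, C9-OH; C1-OTBS, C10-OPMB; 2Z, 6E, 9R)
Conditions: i-Bu2AlH (4 equiv), CH2Cl2, −78 to −20 °C; aq. potassium sodium tartrate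
Reagents that add atoms: none
Why: i-Bu2AlH reduces the α-alkylidene lactone in 1,2-fashion through the lactol to the 2-alkylidene-1,4-diol without touching the olefins, the PMB ether or the silyl ether.

Step 8
Reactants: 12 seco diol
Product: 13 C14 TBDPS ether (C9-OH free)
Conditions: TBDPSCl (1.05 equiv), imidazole, CH2Cl2, 0 °C
Reagents that add atoms: tert-butyldiphenylsilyl chloride, CC(C)(C)[Si](Cl)(c1ccccc1)c1ccccc1
Why: The bulky silyl chloride should silylate the primary allylic C14 hydroxyl much faster than the secondary C9 hydroxyl (steric differentiation).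

Step 9
Reactants: 13 C14 TBDPS ether
Product: 14 C9 TBS ether (C1-OTBS, C9-OTBS, C10-OPMB, C14-OTBDPS)
Conditions: TBSOTf, 2,6-lutidine, CH2Cl2, −78 to 0 °C
Reagents that add atoms: tert-butyldimethylsilyl triflate, CC(C)(C)[Si](C)(C)OS(=O)(=O)C(F)(F)F
Why: Silyl triflate silylation of the remaining secondary alcohol; O9 (TBS) and O14 (TBDPS) are now distinguishable, which the endgame requires.

Step 10
Reactants: 14 fully protected seco compound
Product: 15 C10 primary alcohol
Conditions: DDQ, CH2Cl2/pH 7 buffer, 0 °C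
Reagents that add atoms: none
Why: Oxidative PMB cleavage by DDQ (hydride abstraction, then hydrolysis of the oxocarbenium ion) leaves silyl ethers and trisubstituted olefins untouched.

Step 11
Reactants: 15 C10 alcohol
Product: 16 C10 aldehyde (α-silyloxy aldehyde, 9R)
Conditions: Dess–Martin periodinane, pyridine, CH2Cl2, 0 °C to rt
Reagents that add atoms: none
Why: Dess–Martin oxidation under buffered, non-basic conditions should give the α-silyloxy aldehyde without epimerising C9; it is used at once.

Step 12
Reactants: 16 C10 aldehyde; 17 ethyl 2-[bis(2,2,2-trifluoroethoxy)phosphoryl]propanoate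
Product: 18 ethyl (10Z)-enoate (C12 ester; 2Z, 6E, 10Z, 9R)
Conditions: 17, KN(SiMe3)2, 18-crown-6, THF, −78 °C; then 16
Reagents that add atoms: none
Why: Still–Gennari olefination: the bis(trifluoroethyl) phosphonate under dissociating conditions eliminates from the kinetic adduct and should deliver the Z-trisubstituted enoate (C9 cis to C12), the cold, fast reaction preserving C9.

Step 13
Reactants: 18 Z-enoate
Product: 19 C12 allylic alcohol
Conditions: i-Bu2AlH, CH2Cl2, −78 °C; aq. potassium sodium tartrate
Reagents that add atoms: none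
Why: 1,2-Reduction of the enoate to the allylic alcohol with retention of the Z geometry.

Step 14
Reactants: 19 C12 allylic alcohol
Product: 20 C12 allylic chloride
Conditions: NCS, Me2S, CH2Cl2, −20 to 0 °C
Reagents that add atoms: N-chlorosuccinimide, O=C1CCC(=O)N1Cl
Why: Corey–Kim chlorination converts the primary allylic alcohol through its alkoxysulfonium salt into the chloride by direct SN2 displacement, without allylic transposition, under neutral conditions that silyl ethers tolerate.

Step 15
Reactants: 20 C12 chloride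
Product: 21 hydroxy chloride (C1-OH, C12-Cl)
Conditions: HF·pyridine, pyridine, THF, 0 °C
Reagents that add atoms: none
Why: Buffered HF·pyridine should remove the unhindered primary allylic TBS ether at O1 well before the hindered secondary TBS ether at O9 or the TBDPS ether, and it does not displace the allylic chloride.

Step 16
Reactants: 21 hydroxy chloride
Product: 22 (3Z,5R,7E,11Z)-5-[(tert-butyldimethylsilyl)oxy]-7-{[(tert-butyldiphenylsilyl)oxy]methyl}-3,11-dimethyl-1-oxacyclotrideca-3,7,11-triene (13-membered ether C1–O–C12)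
Conditions: NaH, n-Bu4NI (cat.), THF, 0.003 M (syringe-pump addition), 60 °C
Reagents that add atoms: none
Why: Intramolecular Williamson etherification: the C1 alkoxide displaces the C12 allylic chloride (SN2, iodide catalysis) under high dilution, with the three cis-configured olefins as turn elements; the alkoxide is remote from both silyl ethers, so silyl migration cannot intervene.

Step 17
Reactants: 22 13-membered bis-allylic ether
Product: 24 cyclodecadienol (1R,9R,10R; C1-OH; C9-OTBS; C14-OTBDPS; C10 isopropenyl; 2Z; 6E), via C1-lithio ether 23 (not isolated)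
Conditions: n-BuLi, THF/hexane, −78 to −20 °C; aq. NH4Cl
Reagents that add atoms: none
Why: n-BuLi, pre-coordinated to the ether oxygen, removes an allylic proton at C1 to give the allyl-stabilised α-oxy carbanion 23, which bonds to C10 suprafacially through a five-membered envelope array (C1, O, C12, C11, C10) while O–C12 breaks and the C10=C11 π bond moves to C11=C12 (isopropenyl), leaving the C1 lithium alkoxide. The closest known reaction type is the [2,3]-Wittig ring contraction of 13-membered diallylic ethers of this same substitution pattern to cyclodecadienols. The ten-membered carbocycle is closed transannularly (13 to 10) inside the existing ring, so the entropic price was already paid in the C–O cyclisation of step 16. C1 is controlled by the Z geometry of C10=C11 with C2 exo on the envelope, which should give the 1,10-cis (syn) relationship; C10 is controlled by C9, whose hydrogen eclipses the olefin to avoid allylic 1,3-strain with C12, so that C1 arrives anti to the C9–OTBS bond. The step needs lithiation at C1 instead of C12 or C14 and a [2,3] in preference to a [1,2] shift: C1 is the least hindered O–CH2 (C12 is flanked by the C11 methyl and the cis C9 silyloxy group, C14 sits on a bulky, weakly coordinating TBDPS ether), a C12 anion could rearrange only by creating a quaternary C3, and the low temperature disfavours the radical [1,2] pathway.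

Step 18
Reactants: 24 cyclodecadienol
Product: 25 1,9-diol (1R,9R,10S; C14-OTBDPS; C10 isopropenyl)
Conditions: HF·pyridine, THF, 0 °C to rt
Reagents that add atoms: none
Why: Under acidic fluoride conditions a TBS ether is cleaved far faster than a TBDPS ether, so the C9 hydroxyl should be released while O14 stays protected and no lactol can form yet.

Step 19
Reactants: 25 1,9-diol
Product: 26 1,9-diacetate (C14-OTBDPS; C10 isopropenyl)
Conditions: Ac2O, pyridine, DMAP (cat.), CH2Cl2, rt
Reagents that add atoms: acetic anhydride, CC(=O)OC(C)=O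
Why: DMAP-catalysed acylation installs both acetates of the target (O1 and O9) in one operation with retention at both carbinol centres.

Step 20
Reactants: 26 diacetate
Product: 27 isopropyl diacetate (C14-OTBDPS)
Conditions: H2 (1 atm), RhCl(PPh3)3 (10 mol %), benzene, rt
Reagents that add atoms: none
Why: Homogeneous hydrogenation with RhCl(PPh3)3 should saturate the 1,1-disubstituted isopropenyl olefin and leave the two trisubstituted ring olefins, the allylic acetate and the allylic silyl ether untouched; no stereocentre is created.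

Step 21
Reactants: 27 isopropyl diacetate
Product: 28 C14 allylic alcohol
Conditions: HF·pyridine, THF, rt
Reagents that add atoms: none
Why: Fluoride-driven cleavage of the primary TBDPS ether under non-basic conditions, which avoids acetate migration or hydrolysis.

Step 22
Reactants: 28 C14 allylic alcohol
Product: 29 C14 enal
Conditions: Dess–Martin periodinane, pyridine, CH2Cl2, rt
Reagents that add atoms: none
Why: Dess–Martin oxidation of the primary allylic alcohol to the enal; with O9 acetylated no lactol can form, and the E (ring-cis) geometry at C6=C7 is the stable one.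

Step 23
Reactants: 29 C14 enal
Product: 30 target acid CNP0172943.1 (1R,9R,10S; 2Z; 6E)
Conditions: NaClO2, NaH2PO4, 2-methyl-2-butene, t-BuOH/H2O, rt
Reagents that add atoms: sodium chlorite, [Na+].[O-]Cl=O
Why: Pinnick oxidation converts the enal into the carboxylic acid, with 2-methyl-2-butene scavenging hypochlorous acid so that the trisubstituted olefins, the acetates and the stereocentres stay intact.

Compound list

1 | nerol, (2Z)-3,7-dimethylocta-2,6-dien-1-ol | CC(C)=CCC/C(C)=C\CO | starting material
2 | nerol TBS ether | CC(C)=CCC/C(C)=C\CO[Si](C)(C)C(C)(C)C | intermediate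
3 | 6,7-epoxide of 2 (racemic at the oxirane CH) | CC1(C)OC1CC/C(C)=C\CO[Si](C)(C)C(C)(C)C | intermediate
4 | vicinal diol from 3 (racemic; not isolated) | CC(C)(O)C(O)CC/C(C)=C\CO[Si](C)(C)C(C)(C)C | intermediate
5 | (Z)-6-[(tert-butyldimethylsilyl)oxy]-4-methylhex-4-enal (C1–C6) | O=CCC/C(C)=C\CO[Si](C)(C)C(C)(C)C | intermediate
6 | (S)-glycidol | OC[C@H]1CO1 | starting material
7 | (R)-2-{[(4-methoxybenzyl)oxy]methyl}oxirane | COc1ccc(COC[C@H]2CO2)cc1 | intermediate
8 | triethyl phosphonoacetate | CCOC(=O)CP(=O)(OCC)OCC | starting material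
9 | ethyl (4R)-2-(diethoxyphosphoryl)-4-hydroxy-5-[(4-methoxybenzyl)oxy]pentanoate (sodium alkoxide in the flask; mixture at C2; not isolated) | CCOC(=O)C(C[C@@H](O)COCc1ccc(OC)cc1)P(=O)(OCC)OCC | intermediate
10 | diethyl [(5R)-5-{[(4-methoxybenzyl)oxy]methyl}-2-oxooxolan-3-yl]phosphonate (mixture at C3) | CCOP(=O)(OCC)C1C[C@H](COCc2ccc(OC)cc2)OC1=O | intermediate
11 | (3E,5R)-alkylidene lactone (C1-OTBS, C10-OPMB) | CC(C)(C)[Si](C)(C)OC/C=C(/C)CC/C=C1\C[C@H](COCc2ccc(OC)cc2)OC1=O | intermediate
12 | seco diol, (2E,4R)-2-{(4Z)-6-[(tert-butyldimethylsilyl)oxy]-4-methylhex-4-en-1-ylidene}-5-[(4-methoxybenzyl)oxy]pentane-1,4-diol | CC(C)(C)[Si](C)(C)OC/C=C(/C)CC/C=C(/CO)C[C@@H](O)COCc1ccc(OC)cc1 | intermediate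
13 | C14 TBDPS ether of 12 (C9-OH, 9R) | CC(C)(C)[Si](C)(C)OC/C=C(/C)CC/C=C(/CO[Si](c1ccccc1)(c1ccccc1)C(C)(C)C)C[C@@H](O)COCc1ccc(OC)cc1 | intermediate
14 | C9 TBS, C14 TBDPS, C10 PMB, C1 TBS seco compound (9R) | CC(C)(C)[Si](C)(C)OC/C=C(/C)CC/C=C(/CO[Si](c1ccccc1)(c1ccccc1)C(C)(C)C)C[C@@H](O[Si](C)(C)C(C)(C)C)COCc1ccc(OC)cc1 | intermediate
15 | C10 primary alcohol (9R) | CC(C)(C)[Si](C)(C)OC/C=C(/C)CC/C=C(/CO[Si](c1ccccc1)(c1ccccc1)C(C)(C)C)C[C@@H](O[Si](C)(C)C(C)(C)C)CO | intermediate
16 | C10 aldehyde (9R) | CC(C)(C)[Si](C)(C)OC/C=C(/C)CC/C=C(/CO[Si](c1ccccc1)(c1ccccc1)C(C)(C)C)C[C@@H](O[Si](C)(C)C(C)(C)C)C=O | intermediate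
17 | ethyl 2-[bis(2,2,2-trifluoroethoxy)phosphoryl]propanoate | CCOC(=O)C(C)P(=O)(OCC(F)(F)F)OCC(F)(F)F | starting material
18 | ethyl (10Z)-enoate (2Z, 6E, 10Z, 9R) | CC(C)(C)[Si](C)(C)OC/C=C(/C)CC/C=C(/CO[Si](c1ccccc1)(c1ccccc1)C(C)(C)C)C[C@@H](O[Si](C)(C)C(C)(C)C)/C=C(/C)C(=O)OCC | intermediate
19 | C12 allylic alcohol (9R) | CC(C)(C)[Si](C)(C)OC/C=C(/C)CC/C=C(/CO[Si](c1ccccc1)(c1ccccc1)C(C)(C)C)C[C@@H](O[Si](C)(C)C(C)(C)C)/C=C(/C)CO | intermediate
20 | C12 allylic chloride (9R) | CC(C)(C)[Si](C)(C)OC/C=C(/C)CC/C=C(/CO[Si](c1ccccc1)(c1ccccc1)C(C)(C)C)C[C@@H](O[Si](C)(C)C(C)(C)C)/C=C(/C)CCl | intermediate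
21 | hydroxy chloride, C1-OH and C12-Cl (9R) | OC/C=C(/C)CC/C=C(/CO[Si](c1ccccc1)(c1ccccc1)C(C)(C)C)C[C@@H](O[Si](C)(C)C(C)(C)C)/C=C(/C)CCl | intermediate
22 | (3Z,5R,7E,11Z)-5-[(tert-butyldimethylsilyl)oxy]-7-{[(tert-butyldiphenylsilyl)oxy]methyl}-3,11-dimethyl-1-oxacyclotrideca-3,7,11-triene | C1/C=C(/C)CC/C=C(/CO[Si](c2ccccc2)(c2ccccc2)C(C)(C)C)C[C@@H](O[Si](C)(C)C(C)(C)C)/C=C(/C)CO1 | intermediate
23 | C1-lithio derivative of 22 (configurationally labile at C1; not isolated) | [Li]C1/C=C(/C)CC/C=C(/CO[Si](c2ccccc2)(c2ccccc2)C(C)(C)C)C[C@@H](O[Si](C)(C)C(C)(C)C)/C=C(/C)CO1 | intermediate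
24 | (1R,2Z,6E,9R,10R)-9-[(tert-butyldimethylsilyl)oxy]-7-{[(tert-butyldiphenylsilyl)oxy]methyl}-3-methyl-10-(prop-1-en-2-yl)cyclodeca-2,6-dien-1-ol | O[C@@H]1/C=C(/C)CC/C=C(/CO[Si](c2ccccc2)(c2ccccc2)C(C)(C)C)C[C@@H](O[Si](C)(C)C(C)(C)C)[C@@H]1C(C)=C | intermediate
25 | 1,9-diol (1R,9R,10S; C14-OTBDPS; C10 isopropenyl) | O[C@@H]1/C=C(/C)CC/C=C(/CO[Si](c2ccccc2)(c2ccccc2)C(C)(C)C)C[C@@H](O)[C@@H]1C(C)=C | intermediate
26 | 1,9-diacetate (1R,9R,10S; C14-OTBDPS; C10 isopropenyl) | CC(=O)O[C@@H]1/C=C(/C)CC/C=C(/CO[Si](c2ccccc2)(c2ccccc2)C(C)(C)C)C[C@@H](OC(C)=O)[C@@H]1C(C)=C | intermediate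
27 | 1,9-diacetate, C10 isopropyl (1R,9R,10S; C14-OTBDPS) | CC(=O)O[C@@H]1/C=C(/C)CC/C=C(/CO[Si](c2ccccc2)(c2ccccc2)C(C)(C)C)C[C@@H](OC(C)=O)[C@@H]1C(C)C | intermediate
28 | C14 allylic alcohol diacetate (1R,9R,10S) | CC(=O)O[C@@H]1/C=C(/C)CC/C=C(/CO)C[C@@H](OC(C)=O)[C@@H]1C(C)C | intermediate
29 | C14 enal diacetate (1R,9R,10S) | CC(=O)O[C@@H]1/C=C(/C)CC/C=C(/C=O)C[C@@H](OC(C)=O)[C@@H]1C(C)C | intermediate
30 | CNP0172943.1, (1R,2Z,6E,9R,10S)-1,9-diacetoxy-3-methyl-10-isopropylcyclodeca-2,6-diene-7-carboxylic acid (ring numbering of the target) | CC(=O)O[C@@H]1/C=C(/C)CC/C=C(/C(=O)O)C[C@@H](OC(C)=O)[C@@H]1C(C)C | target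

Total step count: 23. Longest linear sequence: 21 steps (nerol through steps 1–3 and 6–23); the glycidol branch (steps 4–5) joins at step 6.

Steps most likely to fail

Step 17. What may go wrong: lithiation at C12 or C14 instead of C1 (followed by 1,4-elimination of the C9 silyloxy group, a shift onto C3 or a silyl migration), or a competing [1,2]-shift. Fallback: the ether route is left at hydroxy chloride 21 and C1–C10 is closed by carbonyl allylation. MnO2 in CH2Cl2 oxidises the C1 allylic alcohol to the Z-enal chloride F1. CrCl2 in THF at high dilution (Nozaki–Hiyama–Kishi allylation) then adds the C12 allylchromium through C10 to the aldehyde and closes the ten-membered ring, with C10 expected to be attacked anti to the C9 silyloxy group for the same allylic-strain reason. Its chair transition state should favour the anti adduct, that is the C1-epimeric cyclodecadienol F2. Mitsunobu inversion (PPh3, diisopropyl azodicarboxylate, 4-nitrobenzoic acid) would give the (1R)-4-nitrobenzoate F3, and K2CO3 in MeOH returns the route at 24.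

Step 16. What may go wrong: intermolecular etherification (oligomerisation) outrunning the 13-membered closure, or SN2′ attack at C10. Fallback: the other C–O bond is closed, with the less hindered C1 terminus as the electrophile. From ester 18, HF·pyridine/pyridine frees the C1 alcohol F4, and NCS/Me2S converts it into the C1 chloride F5. i-Bu2AlH at −78 °C reduces the ester to the C12 alcohol F6. EtMgBr in THF/HMPA at high dilution (a magnesium alkoxide, which should not readily pass the neighbouring silyl group from O9 to O12) closes the ring and returns the route at 22.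

Step 18. What may go wrong: concurrent loss of the primary TBDPS ether, or stalled cleavage of the hindered secondary TBS ether. Fallback: selectivity is given up in the cleavage and recovered in a silylation. From 24, Bu4NF in THF removes both silyl groups to give the triol F7. TBDPSCl/imidazole at −20 °C then re-silylates only the primary allylic C14 hydroxyl and returns the route at 25.

Further compounds

F1 | step 17 | Z-enal chloride (C1 aldehyde, C12-Cl; 9R) | O=C/C=C(/C)CC/C=C(/CO[Si](c1ccccc1)(c1ccccc1)C(C)(C)C)C[C@@H](O[Si](C)(C)C(C)(C)C)/C=C(/C)CCl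
F2 | step 17 | C1 epimer of 24 (1S,9R,10R) | O[C@H]1/C=C(/C)CC/C=C(/CO[Si](c2ccccc2)(c2ccccc2)C(C)(C)C)C[C@@H](O[Si](C)(C)C(C)(C)C)[C@@H]1C(C)=C
F3 | step 17 | (1R)-4-nitrobenzoate of 24 | O=C(O[C@@H]1/C=C(/C)CC/C=C(/CO[Si](c2ccccc2)(c2ccccc2)C(C)(C)C)C[C@@H](O[Si](C)(C)C(C)(C)C)[C@@H]1C(C)=C)c1ccc(cc1)[N+](=O)[O-]
F4 | step 16 | C1 alcohol of ester 18 | OC/C=C(/C)CC/C=C(/CO[Si](c1ccccc1)(c1ccccc1)C(C)(C)C)C[C@@H](O[Si](C)(C)C(C)(C)C)/C=C(/C)C(=O)OCC
F5 | step 16 | C1 chloride of ester 18 | ClC/C=C(/C)CC/C=C(/CO[Si](c1ccccc1)(c1ccccc1)C(C)(C)C)C[C@@H](O[Si](C)(C)C(C)(C)C)/C=C(/C)C(=O)OCC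
F6 | step 16 | C1 chloride, C12 alcohol | ClC/C=C(/C)CC/C=C(/CO[Si](c1ccccc1)(c1ccccc1)C(C)(C)C)C[C@@H](O[Si](C)(C)C(C)(C)C)/C=C(/C)CO
F7 | step 18 | triol (C1-OH, C9-OH, C14-OH; C10 isopropenyl) | O[C@@H]1/C=C(/C)CC/C=C(/CO)C[C@@H](O)[C@@H]1C(C)=C
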